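**Plan**

- Retrosynthetic cuts: the four O-benzyl groups; then the CH2–aryl bond between the side-chain methylene on C3 of lactone 1 and ring B, giving spiro-oxirane 11 and aryl iodide 24; in 24 the C3–CH2(ring D) bond and the ring B–ring C biaryl bond; in both lactones the C4–CH2Ar bond, back to dimethyl (R)-malate.
- Forward order: the B–C biaryl is made first (Suzuki) and iodinated para to the ring B hydroxyl; each lactone ring arises from an alkylated malate (dioxolanone, borane, lactonisation); lactone 1 is taken to the spiro-oxirane, lactone 2 receives ring D; the halves are joined and the benzyl ethers removed.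
- Stereochemistry: both C4 centres come from (R)-malate by anti-selective Fráter–Seebach alkylation; both C3 carbinol centres come from C–C bond formation on the α-oxido lactone enolate anti to the C4 benzyl group, which leaves OH cis to it; the key step touches no stereocentre.
- Enabling feature: the methylene to be joined sits next to the quaternary carbinol C3, itself α to the lactone C=O, so the C3(O)–CH2 pair is a spiro-oxirane that can be opened only at CH2; its partner carbon on ring B is para to the phenolic oxygen, with OMe and ring C on both ortho positions, so iodine goes there selectively and the carbon–iodine bond has two ortho hydrogens.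

Key step: step 18

Remark on names: lactone = oxolan-2-one numbered O1, C2 (C=O), C3, C4, C5; Ar1 = 4-(benzyloxy)-3-methoxyphenyl; Ar2 = 4-(benzyloxy)-3-[2-(benzyloxy)-5-iodo-3-methoxyphenyl]-5-methoxyphenyl. All chiral compounds are single enantiomers fixed by commercial dimethyl (R)-malate.

**Route**

Step 1
Reactants: 1 4-(benzyloxy)-3-methoxybenzyl alcohol
Product: 2 4-(benzyloxy)-3-methoxybenzyl bromide (Ar1-CH2Br)
Conditions: PBr3 (0.4 equiv), Et2O, 0 °C
Reagents that add atoms: phosphorus tribromide, BrP(Br)Br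
Why: The benzylic alcohol is converted through its phosphite ester into the bromide by bromide displacement (PBr3 bromination), a standard reaction for alkoxybenzyl alcohols that leaves the aryl benzyl ether intact.

Step 2
Reactants: 3 dimethyl (R)-malate; 2 4-(benzyloxy)-3-methoxybenzyl bromide
Product: 4 dimethyl (2R,3S)-2-hydroxy-3-(Ar1-methyl)butanedioate
Conditions: LiN(SiMe3)2 (2.1 equiv), THF, −78 → −20 °C; then 2, −78 → 0 °C; aqueous work-up
Reagents that add atoms: none
Why: Fráter–Seebach alkylation, in which the chelated dilithium alkoxide-enolate of the malate is alkylated on the face anti to the C2 alkoxide, should set the new C3 centre as S under control of the malate C2 centre.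

Step 3
Reactants: 4 dimethyl (2R,3S)-2-hydroxy-3-(Ar1-methyl)butanedioate
Product: 5 (2R,3S)-2-hydroxy-3-(Ar1-methyl)butanedioic acid
Conditions: LiOH·H2O (4 equiv), THF/H2O, 0 °C → rt; then 1 M HCl to pH 2
Reagents that add atoms: lithium hydroxide, LiOH, [Li+].[OH-] (supplies the new carboxyl oxygens)
Why: Saponification of both methyl esters by acyl–oxygen cleavage under mild conditions should not epimerise either centre, because the dicarboxylate resists enolisation.

Step 4
Reactants: 5 (2R,3S)-2-hydroxy-3-(Ar1-methyl)butanedioic acid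
Product: 6 (2S)-3-Ar1-2-[(4R)-2,2-dimethyl-5-oxo-1,3-dioxolan-4-yl]propanoic acid
Conditions: 2,2-dimethoxypropane (5 equiv), TsOH·H2O (5 mol %), CH2Cl2, rt
Reagents that add atoms: 2,2-dimethoxypropane, COC(C)(C)OC
Why: Acid-catalysed acetal exchange engages the α-hydroxy acid in the favoured five-membered dioxolanone and so tells the two carboxyl groups apart without touching a stereocentre.

Step 5
Reactants: 6 (2S)-3-Ar1-2-[(4R)-2,2-dimethyl-5-oxo-1,3-dioxolan-4-yl]propanoic acid
Product: 8 (3R,4R)-3-hydroxy-4-(Ar1-methyl)oxolan-2-one (OH cis to the benzyl group), via hydroxy dioxolanone 7 (not isolated)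
Conditions: BH3·SMe2 (1.3 equiv), THF, 0 °C → rt; MeOH; then TsOH·H2O (10 mol %), CH2Cl2, rt
Reagents that add atoms: none
Why: Borane reduces the free carboxylic acid far faster than the ester-type dioxolanone carbonyl, and under acid the new primary alcohol then attacks that carbonyl in a 5-exo-trig lactonisation that expels acetone and frees the C3 hydroxyl with both centres unchanged.

Step 6
Reactants: 8 (3R,4R)-3-hydroxy-4-(Ar1-methyl)oxolan-2-one
Product: 9 (3S,4R)-3-hydroxy-3-(hydroxymethyl)-4-(Ar1-methyl)oxolan-2-one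
Conditions: LiN(SiMe3)2 (2.3 equiv), THF, −78 °C; CH2O gas (from cracked paraformaldehyde, excess), −78 → −40 °C; aqueous work-up
Reagents that add atoms: formaldehyde, C=O
Why: Aldol addition of the dilithium alkoxide-enolate to monomeric formaldehyde should occur on the face anti to the C4 benzyl group, as in C-alkylations of α-hydroxy-β-benzyl-γ-butyrolactone dianions, so that the hydroxymethyl group ends trans and the tertiary hydroxyl cis to that benzyl group.

Step 7
Reactants: 9 (3S,4R)-3-hydroxy-3-(hydroxymethyl)-4-(Ar1-methyl)oxolan-2-one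
Product: 11 (3S,7R)-7-(Ar1-methyl)-1,5-dioxaspiro[2.4]heptan-4-one (oxirane O cis to the benzyl group), via primary tosylate 10 (not isolated)
Conditions: TsCl (1.1 equiv), Et3N (2 equiv), Me3N·HCl (10 mol %), CH2Cl2, 0 °C; then DBU (1.5 equiv), rt
Reagents that add atoms: none
Why: Selective sulfonylation of the primary hydroxyl followed by intramolecular Williamson closure (3-exo-tet) by the tertiary alkoxide gives the oxirane without breaking a bond at the quaternary centre, whose configuration is therefore retained.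

Step 8
Reactants: 12 5-iodovanillin; 13 (2-hydroxy-3-methoxyphenyl)boronic acid
Product: 14 4-hydroxy-3-(2-hydroxy-3-methoxyphenyl)-5-methoxybenzaldehyde
Conditions: Pd(PPh3)4 (3 mol %), K2CO3 (3 equiv), 1,4-dioxane/H2O, 85 °C
Reagents that add atoms: none
Why: Suzuki–Miyaura coupling (oxidative addition of zerovalent palladium into the carbon–iodine bond, transmetalation of the boronate, reductive elimination) tolerates the free phenols and the aldehyde in aqueous base.

Step 9
Reactants: 14 4-hydroxy-3-(2-hydroxy-3-methoxyphenyl)-5-methoxybenzaldehyde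
Product: 15 4-hydroxy-3-(2-hydroxy-5-iodo-3-methoxyphenyl)-5-methoxybenzaldehyde
Conditions: N-iodosuccinimide (1.0 equiv), MeCN, 0 °C, dark
Reagents that add atoms: N-iodosuccinimide, O=C1CCC(=O)N1I
Why: Electrophilic aromatic iodination is directed para to the hydroxyl of the non-formylated ring, the only free ortho or para position of either phenol, while the formyl-bearing ring is deactivated.

Step 10
Reactants: 15 4-hydroxy-3-(2-hydroxy-5-iodo-3-methoxyphenyl)-5-methoxybenzaldehyde
Product: 16 Ar2-CHO [4-(benzyloxy)-3-[2-(benzyloxy)-5-iodo-3-methoxyphenyl]-5-methoxybenzaldehyde]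
Conditions: BnBr (2.5 equiv), K2CO3 (3 equiv), DMF, 60 °C
Reagents that add atoms: benzyl bromide, BrCc1ccccc1
Why: Double Williamson etherification of the two phenoxides with benzyl bromide.

Step 11
Reactants: 16 Ar2-CHO
Product: 17 Ar2-CH2OH
Conditions: NaBH4 (1 equiv), THF/MeOH, 0 °C
Reagents that add atoms: none
Why: Chemoselective borohydride reduction of the aldehyde, to which the aryl iodide and the benzyl ethers are inert.

Step 12
Reactants: 17 Ar2-CH2OH
Product: 18 Ar2-CH2Br
Conditions: PBr3 (0.4 equiv), CH2Cl2, 0 °C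
Reagents that add atoms: phosphorus tribromide, BrP(Br)Br
Why: PBr3 bromination of the benzylic alcohol as in step 1, with the aryl iodide and ethers untouched.

Step 13
Reactants: 3 dimethyl (R)-malate; 18 Ar2-CH2Br
Product: 19 dimethyl (2R,3S)-2-hydroxy-3-(Ar2-methyl)butanedioate
Conditions: LiN(SiMe3)2 (2.1 equiv), THF, −78 → −20 °C; then 18, −78 → 0 °C; aqueous work-up
Reagents that add atoms: none
Why: Fráter–Seebach alkylation as in step 2, with a silylamide base mild enough not to metalate the iodoarene, should again give the anti (2R,3S) product under control of the malate centre.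

Step 14
Reactants: 19 dimethyl (2R,3S)-2-hydroxy-3-(Ar2-methyl)butanedioate
Product: 20 (2R,3S)-2-hydroxy-3-(Ar2-methyl)butanedioic acid
Conditions: LiOH·H2O (4 equiv), THF/H2O, 0 °C → rt; then 1 M HCl to pH 2
Reagents that add atoms: lithium hydroxide, LiOH, [Li+].[OH-] (supplies the new carboxyl oxygens)
Why: Mild saponification of both esters as in step 3, without epimerisation and without effect on the aryl iodide.

Step 15
Reactants: 20 (2R,3S)-2-hydroxy-3-(Ar2-methyl)butanedioic acid
Product: 21 (2S)-3-Ar2-2-[(4R)-2,2-dimethyl-5-oxo-1,3-dioxolan-4-yl]propanoic acid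
Conditions: 2,2-dimethoxypropane (5 equiv), TsOH·H2O (5 mol %), CH2Cl2, rt
Reagents that add atoms: 2,2-dimethoxypropane, COC(C)(C)OC
Why: Five-membered dioxolanone formation across the α-hydroxy acid, as in step 4, differentiates the two carboxyl groups.

Step 16
Reactants: 21 (2S)-3-Ar2-2-[(4R)-2,2-dimethyl-5-oxo-1,3-dioxolan-4-yl]propanoic acid
Product: 23 (3R,4R)-3-hydroxy-4-(Ar2-methyl)oxolan-2-one, via hydroxy dioxolanone 22 (not isolated)
Conditions: BH3·SMe2 (1.3 equiv), THF, 0 °C → rt; MeOH; then TsOH·H2O (10 mol %), CH2Cl2, rt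
Reagents that add atoms: none
Why: Chemoselective borane reduction of the free acid and acid-catalysed 5-exo-trig lactonisation with loss of acetone, as in step 5, neither of which affects the aryl iodide or the stereocentres.

Step 17
Reactants: 23 (3R,4R)-3-hydroxy-4-(Ar2-methyl)oxolan-2-one; 2 4-(benzyloxy)-3-methoxybenzyl bromide
Product: 24 (3R,4R)-3-hydroxy-3-(Ar1-methyl)-4-(Ar2-methyl)oxolan-2-one
Conditions: LiN(SiMe3)2 (2.2 equiv), THF/DMPU, −78 °C; 2 (1.2 equiv), −78 → −20 °C; aqueous work-up
Reagents that add atoms: none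
Why: C-Benzylation of the dilithium alkoxide-enolate on the face anti to the C4 arylmethyl group, a well-precedented enolate alkylation for this lactone class, sets the quaternary carbinol with the hydroxyl cis to that group.

Step 18
Reactants: 11 (3S,7R)-7-(Ar1-methyl)-1,5-dioxaspiro[2.4]heptan-4-one; 24 (3R,4R)-3-hydroxy-3-(Ar1-methyl)-4-(Ar2-methyl)oxolan-2-one
Product: 26 tetra-O-benzyl ether of the target (both lactones 3R,4R), via iodohydrin 25 (not isolated)
Conditions: NiCl2(dme) (10 mol %), 2,2'-bipyridine (10 mol %), NaI (25 mol %), Et3N·HCl (1.0 equiv), Mn powder (2 equiv), DMPU, 30 °C; 11 (1.5 equiv)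
Reagents that add atoms: none
Why: Iodide, with Et3N·HCl as proton source, opens the spiro-oxirane of 11 by SN2 attack at its only unsubstituted carbon to give iodohydrin 25, while zerovalent nickel–bipyridine adds oxidatively into the unhindered carbon–iodine bond of 24; monovalent nickel then abstracts iodine from 25, the primary β-hydroxy radical is captured by the arylnickel species, and reductive elimination from trivalent nickel forms the CH2–aryl bond, with Mn returning the catalyst to the zerovalent state. The closest known reaction type is the nickel-catalysed cross-electrophile coupling of terminal epoxides with aryl halides under iodide co-catalysis (and of primary alkyl iodides with aryl iodides), applied here to a 2,2-disubstituted glycidic lactone. No ring is closed; the oxirane is a temporary ring that is opened. No new stereocentre is formed: the carbinol carbon keeps the configuration fixed in 11 because its C–O bond is never broken and the radical sits one carbon away. The step needs regioselective opening at CH2, which the quaternary, carbonyl-bearing carbinol carbon secures, and cross- over homo-coupling, which the different activation of the sp2 iodide (oxidative addition) and the sp3 iodide (radical formation) secures, helped by the slow release of 25 and the excess of 11.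

Step 19
Reactants: 26 tetra-O-benzyl ether of the target
Product: 27 target CNP0218652.1
Conditions: H2 (1 atm), 10% Pd/C, EtOAc/MeOH, rt
Reagents that add atoms: none
Why: Hydrogenolysis of the four aryl benzyl ethers over palladium, to which the lactones, the homobenzylic tertiary alcohols and the biaryl are inert.

**Compound list**

1 | 4-(benzyloxy)-3-methoxybenzyl alcohol | COc1cc(CO)ccc1OCc1ccccc1 | starting material
2 | 4-(benzyloxy)-3-methoxybenzyl bromide (Ar1-CH2Br) | COc1cc(CBr)ccc1OCc1ccccc1 | intermediate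
3 | dimethyl (R)-malate [dimethyl (2R)-2-hydroxybutanedioate] | COC(=O)C[C@@H](O)C(=O)OC | starting material
4 | dimethyl (2R,3S)-2-hydroxy-3-(Ar1-methyl)butanedioate | COC(=O)[C@H](O)[C@H](Cc1ccc(OCc2ccccc2)c(OC)c1)C(=O)OC | intermediate
5 | (2R,3S)-2-hydroxy-3-(Ar1-methyl)butanedioic acid | OC(=O)[C@H](O)[C@H](Cc1ccc(OCc2ccccc2)c(OC)c1)C(=O)O | intermediate
6 | (2S)-3-Ar1-2-[(4R)-2,2-dimethyl-5-oxo-1,3-dioxolan-4-yl]propanoic acid | O=C1OC(C)(C)O[C@@H]1[C@H](Cc2ccc(OCc3ccccc3)c(OC)c2)C(=O)O | intermediate
7 | (5R)-5-[(2R)-1-Ar1-3-hydroxypropan-2-yl]-2,2-dimethyl-1,3-dioxolan-4-one | O=C1OC(C)(C)O[C@@H]1[C@H](Cc2ccc(OCc3ccccc3)c(OC)c2)CO | intermediate (not isolated)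
8 | (3R,4R)-3-hydroxy-4-(Ar1-methyl)oxolan-2-one (OH cis to benzyl) | O[C@@H]1[C@H](Cc2ccc(OCc3ccccc3)c(OC)c2)COC1=O | intermediate
9 | (3S,4R)-3-hydroxy-3-(hydroxymethyl)-4-(Ar1-methyl)oxolan-2-one (tertiary OH cis to benzyl) | O[C@]1(CO)[C@H](Cc2ccc(OCc3ccccc3)c(OC)c2)COC1=O | intermediate
10 | [(3S,4R)-3-hydroxy-4-(Ar1-methyl)-2-oxooxolan-3-yl]methyl 4-methylbenzenesulfonate | O[C@]1(COS(=O)(=O)c2ccc(C)cc2)[C@H](Cc2ccc(OCc3ccccc3)c(OC)c2)COC1=O | intermediate (not isolated)
11 | (3S,7R)-7-(Ar1-methyl)-1,5-dioxaspiro[2.4]heptan-4-one (oxirane O cis to benzyl) | C1O[C@@]12[C@H](Cc3ccc(OCc4ccccc4)c(OC)c3)COC2=O | intermediate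
12 | 5-iodovanillin (4-hydroxy-3-iodo-5-methoxybenzaldehyde) | COc1cc(C=O)cc(I)c1O | starting material
13 | (2-hydroxy-3-methoxyphenyl)boronic acid | COc1cccc(B(O)O)c1O | starting material
14 | 4-hydroxy-3-(2-hydroxy-3-methoxyphenyl)-5-methoxybenzaldehyde | COc1cc(C=O)cc(-c2cccc(OC)c2O)c1O | intermediate
15 | 4-hydroxy-3-(2-hydroxy-5-iodo-3-methoxyphenyl)-5-methoxybenzaldehyde | COc1cc(C=O)cc(-c2cc(I)cc(OC)c2O)c1O | intermediate
16 | 4-(benzyloxy)-3-[2-(benzyloxy)-5-iodo-3-methoxyphenyl]-5-methoxybenzaldehyde (Ar2-CHO) | COc1cc(C=O)cc(-c2cc(I)cc(OC)c2OCc2ccccc2)c1OCc1ccccc1 | intermediate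
17 | Ar2-CH2OH, the corresponding benzyl alcohol | COc1cc(CO)cc(-c2cc(I)cc(OC)c2OCc2ccccc2)c1OCc1ccccc1 | intermediate
18 | Ar2-CH2Br, the corresponding benzyl bromide | COc1cc(CBr)cc(-c2cc(I)cc(OC)c2OCc2ccccc2)c1OCc1ccccc1 | intermediate
19 | dimethyl (2R,3S)-2-hydroxy-3-(Ar2-methyl)butanedioate | COC(=O)[C@H](O)[C@H](Cc1cc(OC)c(OCc2ccccc2)c(-c2cc(I)cc(OC)c2OCc2ccccc2)c1)C(=O)OC | intermediate
20 | (2R,3S)-2-hydroxy-3-(Ar2-methyl)butanedioic acid | OC(=O)[C@H](O)[C@H](Cc1cc(OC)c(OCc2ccccc2)c(-c2cc(I)cc(OC)c2OCc2ccccc2)c1)C(=O)O | intermediate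
21 | (2S)-3-Ar2-2-[(4R)-2,2-dimethyl-5-oxo-1,3-dioxolan-4-yl]propanoic acid | O=C1OC(C)(C)O[C@@H]1[C@H](Cc2cc(OC)c(OCc3ccccc3)c(-c3cc(I)cc(OC)c3OCc3ccccc3)c2)C(=O)O | intermediate
22 | (5R)-5-[(2R)-1-Ar2-3-hydroxypropan-2-yl]-2,2-dimethyl-1,3-dioxolan-4-one | O=C1OC(C)(C)O[C@@H]1[C@H](Cc2cc(OC)c(OCc3ccccc3)c(-c3cc(I)cc(OC)c3OCc3ccccc3)c2)CO | intermediate (not isolated)
23 | (3R,4R)-3-hydroxy-4-(Ar2-methyl)oxolan-2-one (OH cis to arylmethyl) | O[C@@H]1[C@H](Cc2cc(OC)c(OCc3ccccc3)c(-c3cc(I)cc(OC)c3OCc3ccccc3)c2)COC1=O | intermediate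
24 | (3R,4R)-3-hydroxy-3-(Ar1-methyl)-4-(Ar2-methyl)oxolan-2-one (OH cis to the C4 arylmethyl group) | COc1cc(C[C@@H]2COC(=O)[C@@]2(O)Cc2ccc(OCc3ccccc3)c(OC)c2)cc(-c2cc(I)cc(OC)c2OCc2ccccc2)c1OCc1ccccc1 | intermediate
25 | (3R,4R)-3-hydroxy-3-(iodomethyl)-4-(Ar1-methyl)oxolan-2-one | O[C@]1(CI)[C@H](Cc2ccc(OCc3ccccc3)c(OC)c2)COC1=O | intermediate (not isolated)
26 | tetra-O-benzyl ether of the target (all four phenols benzylated; both lactones 3R,4R) | COc1cc(C[C@@H]2COC(=O)[C@@]2(O)Cc2cc(OC)c(OCc3ccccc3)c(-c3cc(C[C@@H]4COC(=O)[C@@]4(O)Cc4ccc(OCc5ccccc5)c(OC)c4)cc(OC)c3OCc3ccccc3)c2)ccc1OCc1ccccc1 | intermediate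
27 | CNP0218652.1 | COc1cc(C[C@@H]2COC(=O)[C@@]2(O)Cc2cc(OC)c(O)c(-c3cc(C[C@@H]4COC(=O)[C@@]4(O)Cc4ccc(O)c(OC)c4)cc(OC)c3O)c2)ccc1O | target

**Step count and risks**

Total step count: 19. Longest linear sequence: 12 steps (steps 8 to 19, from 12).

Steps most likely to fail:

1. Step 18. The hindered oxirane may open too slowly, so that reduction of the carbon–iodine bond of 24 or aryl–aryl homocoupling wins; an alkylnickel intermediate may also lose the tertiary hydroxyl by β-elimination. Fallback, from 24 and 8, back at 26: the union is moved to the neighbouring C3–CH2 bond and made by enolate alkylation. Stille coupling of 24 with (tributylstannyl)methanol (Pd(PPh3)4, 1,4-dioxane, 90 °C) should give the hydroxymethyl arene F1. PBr3 (CH2Cl2, 0 °C), to which the tertiary α-hydroxy lactone alcohol is inert, should give the bromomethyl arene F2. Alkylation of the dilithium alkoxide-enolate of 8 with F2 (LiN(SiMe3)2, one extra equivalent for the tertiary hydroxyl of F2; THF/DMPU, −78 °C), anti to the benzyl group as in step 17, should then give 26.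

2. Step 6. The aldol addition is reversible on warming, formaldehyde can oligomerise or be consumed by hydride-transfer side reactions, and so small an electrophile may discriminate less well between the two enolate faces. Fallback, from 8, back at 11 (steps 6 and 7 both replaced): Mannich reaction of the same dianion with dimethylmethyleneiminium iodide (THF, −78 °C), an irreversible and bulkier electrophile, should give the amino alcohol F3 anti to the benzyl group. Exhaustive methylation (MeI, MeCN) gives the trimethylammonium iodide F4. K2CO3 in MeCN should then close the oxirane by displacement of trimethylamine by the tertiary alkoxide, giving 11.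

3. Step 17. The hindered dianion may undergo O-alkylation or incomplete conversion, and facial selectivity may erode at the quaternary centre. Fallback, from 23, back at 24: aldol addition of the dianion of 23 to commercial 4-(benzyloxy)-3-methoxybenzaldehyde, which is more reactive and cannot O-alkylate, should give the benzylic carbinol F5, a mixture of epimers at the new secondary carbinol only. Ionic hydrogenation of the 4-alkoxybenzylic hydroxyl (Et3SiH, BF3·OEt2, CH2Cl2, −78 °C) should then give 24; the tertiary hydroxyl next to the lactone carbonyl cannot ionise.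

**Further compounds**

F1 | step 18 | (3R,4R)-3-hydroxy-3-(Ar1-methyl)-4-({4-(benzyloxy)-3-[2-(benzyloxy)-5-(hydroxymethyl)-3-methoxyphenyl]-5-methoxyphenyl}methyl)oxolan-2-one | COc1cc(C[C@@H]2COC(=O)[C@@]2(O)Cc2ccc(OCc3ccccc3)c(OC)c2)cc(-c2cc(CO)cc(OC)c2OCc2ccccc2)c1OCc1ccccc1
F2 | step 18 | (3R,4R)-3-hydroxy-3-(Ar1-methyl)-4-({4-(benzyloxy)-3-[2-(benzyloxy)-5-(bromomethyl)-3-methoxyphenyl]-5-methoxyphenyl}methyl)oxolan-2-one | COc1cc(C[C@@H]2COC(=O)[C@@]2(O)Cc2ccc(OCc3ccccc3)c(OC)c2)cc(-c2cc(CBr)cc(OC)c2OCc2ccccc2)c1OCc1ccccc1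
F3 | step 6 | (3S,4R)-3-[(dimethylamino)methyl]-3-hydroxy-4-(Ar1-methyl)oxolan-2-one | O[C@]1(CN(C)C)[C@H](Cc2ccc(OCc3ccccc3)c(OC)c2)COC1=O
F4 | step 6 | [(3S,4R)-3-hydroxy-4-(Ar1-methyl)-2-oxooxolan-3-yl]-N,N,N-trimethylmethanaminium iodide | O[C@]1(C[N+](C)(C)C)[C@H](Cc2ccc(OCc3ccccc3)c(OC)c2)COC1=O.[I-]
F5 | step 17 | (3S,4R)-3-hydroxy-3-[hydroxy(Ar1)methyl]-4-(Ar2-methyl)oxolan-2-one, both epimers at the secondary carbinol | COc1cc(C[C@@H]2COC(=O)[C@@]2(O)C(O)c2ccc(OCc3ccccc3)c(OC)c2)cc(-c2cc(I)cc(OC)c2OCc2ccccc2)c1OCc1ccccc1
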